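**Retrosynthetic overview**
1. Target ⇐ Lindlar semi-hydrogenation (sets 15Z) ⇐ Noyori transfer hydrogenation of a macrocyclic ynone (sets C17) ⇐ ring-closing metathesis that forms the dehydropiperidine (C2=C3), the last ring.
2. 15-membered ring ⇐ Pd/Cu carbonylative alkyne–vinyl iodide coupling (C16–C17–C18, CO becomes C17); the ester link is installed beforehand by N-alkylation with a 2-(bromomethyl)acrylate.
3. Spiro-piperidine ⇐ nitro reduction and intramolecular SN2 at C5 (inversion) ⇐ key step: Ni/photoredox radical C-alkylation of a secondary nitronate, forming the C8–C9 bond and the fully substituted N-bearing C9.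
4. C13/C14 ⇐ amine-catalysed Michael addition of propanal to 1-nitrocyclopentene, then Ohira–Bestmann alkyne; C5 ⇐ Brown allylation; chloroalkene ⇐ anti-iodochlorination of but-3-yn-1-ol.
5. Ring order: cyclopentane (bought) → piperidine → macrolactone → dehydropiperidine.

Assumption: atom labels follow the halichlorine skeleton (C1 lactone C=O, C2=C3, N between C5 and C9, C13–C14(CH3), C15=C16, C17–OH, C18=C19(Cl), C21–O, N–CH2 = C22); the target is read as (5R,9S,13R,14S,15Z,17R,18E); compounds 2, 5 and 14 are taken as purchasable.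

**Route**

Step 1
Reactants: 1 propanal; 2 1-nitrocyclopent-1-ene
Product: 3 (2R)-2-[(1R)-2-nitrocyclopentyl]propanal
Conditions: (S)-α,α-diphenylprolinol TMS ether (20 mol%), 4-nitrophenol (20 mol%), 1 (3 equiv), toluene, 0 °C → rt
Reagents that add atoms: none
Why: Enamine-catalysed (Hayashi–Jørgensen) Michael addition of an aldehyde to a nitroalkene; the (S)-catalyst enamine adds through the usual synclinal transition state to give the syn adduct, setting C14 and C13 in the same sense as the (2R,3S) nitrostyrene adducts, while the C–NO2 centre is uncontrolled and is erased in step 6.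

Step 2
Reactants: 3 (2R)-2-[(1R)-2-nitrocyclopentyl]propanal
Product: 4 (1R)-1-[(2R)-but-3-yn-2-yl]-2-nitrocyclopentane
Conditions: dimethyl (1-diazo-2-oxopropyl)phosphonate, K2CO3, MeOH, 0 °C → rt
Reagents that add atoms: dimethyl (1-diazo-2-oxopropyl)phosphonate CC(=O)C(=[N+]=[N-])P(=O)(OC)OC
Why: Ohira–Bestmann (Seyferth–Gilbert) homologation turns the aldehyde into the terminal alkyne under carbonate conditions mild enough to keep the α-methyl centre C14; the nitro group is only reversibly deprotonated.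

Step 3
Reactants: 5 tetrahydrofuran-2-ol
Product: 6 (4S)-hept-6-ene-1,4-diol
Conditions: (+)-Ipc2B(allyl) (2.2 equiv), Et2O, −78 °C → rt; then NaOH, H2O2
Reagents that add atoms: (+)-B-allyldiisopinocampheylborane C=CCB([C@H]1C[C@H]2C[C@@H]([C@@H]1C)C2(C)C)[C@H]1C[C@H]2C[C@@H]([C@@H]1C)C2(C)C
Why: Brown asymmetric allylboration of the open 4-hydroxybutanal tautomer through a chair transition state; the (−)-α-pinene-derived reagent attacks the Re face and gives the (S)-carbinol that becomes C5.

Step 4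
Reactants: 6 (4S)-hept-6-ene-1,4-diol
Product: 7 (4S)-hept-6-ene-1,4-diyl dimethanesulfonate
Conditions: MsCl (2.4 equiv), Et3N, CH2Cl2, 0 °C
Reagents that add atoms: methanesulfonyl chloride CS(=O)(=O)Cl
Why: Sulfonylation of both hydroxyls with excess MsCl outruns tetrahydrofuran formation and does not touch the stereocentre.

Step 5
Reactants: 7 (4S)-hept-6-ene-1,4-diyl dimethanesulfonate
Product: 8 (4S)-7-iodohept-1-en-4-yl methanesulfonate
Conditions: NaI (1.2 equiv), acetone, rt
Reagents that add atoms: sodium iodide [Na+].[I-]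
Why: Finkelstein SN2 displacement is far faster at the primary than at the secondary mesylate, so the C5 mesylate is kept with its configuration.

Step 6
Reactants: 4 (1R)-1-[(2R)-but-3-yn-2-yl]-2-nitrocyclopentane; 8 (4S)-7-iodohept-1-en-4-yl methanesulfonate
Product: 9 (4S)-7-{(1S,2R)-2-[(2R)-but-3-yn-2-yl]-1-nitrocyclopentyl}hept-1-en-4-yl methanesulfonate
Conditions: NiBr2·diglyme (20 mol%), bathocuproine (20 mol%), Ir[dF(CF3)ppy]2(dtbbpy)PF6 (1 mol%), DBU (1.2 equiv), 1,4-dioxane, blue LEDs, 25 °C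
Reagents that add atoms: none
Why: Nickel/photoredox radical C-alkylation of a nitronate: single-electron reduction of the iodide gives the primary C8 radical, which is captured at carbon of the nickel-bound nitronate; A(1,3) strain turns the C13 side chain perpendicular to the planar nitronate, so the C8–C9 bond forms anti to it and the nitro group ends up cis to C14 (C9 S), both C–NO2 epimers of 4 converging on one product.

Step 7
Reactants: 9 (4S)-7-{(1S,2R)-2-[(2R)-but-3-yn-2-yl]-1-nitrocyclopentyl}hept-1-en-4-yl methanesulfonate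
Product: 11 (1R,5S,7R)-1-[(2R)-but-3-yn-2-yl]-7-(prop-2-en-1-yl)-6-azaspiro[4.5]decane, via amino mesylate 10 (not isolated)
Conditions: Zn dust, AcOH, EtOH, 50 °C; then K2CO3, MeCN, 60 °C
Reagents that add atoms: none
Why: Dissolving-metal reduction of the tertiary nitro group leaves alkyne, alkene and mesylate intact, and the resulting α-tertiary amine closes the piperidine by 6-exo-tet SN2 with inversion, turning the (S)-mesylate into (R)-C5.

Step 8
Reactants: 12 but-3-yn-1-ol
Product: 13 (3E)-3-chloro-4-iodobut-3-en-1-ol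
Conditions: ICl (1.1 equiv), CH2Cl2, −78 → 0 °C
Reagents that add atoms: iodine monochloride ClI
Why: Electrophilic anti-iodochlorination of a terminal alkyne (iodonium opened by chloride at the internal carbon) gives the E isomer, in which iodine (the future C17 position) is trans to Cl and cis to C20 as the target requires.

Step 9
Reactants: 13 (3E)-3-chloro-4-iodobut-3-en-1-ol; 14 2-(bromomethyl)prop-2-enoic acid
Product: 15 (3E)-3-chloro-4-iodobut-3-en-1-yl 2-(bromomethyl)prop-2-enoate
Conditions: TsOH·H2O (5 mol%), BHT (trace), toluene, reflux, Dean–Stark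
Reagents that add atoms: none
Why: Fischer esterification with azeotropic water removal, the standard way to esterify this acid without a nucleophilic base that would attack the allylic bromide; it makes the C21–O–C1 ester bond early.

Step 10
Reactants: 11 (1R,5S,7R)-1-[(2R)-but-3-yn-2-yl]-7-(prop-2-en-1-yl)-6-azaspiro[4.5]decane; 15 (3E)-3-chloro-4-iodobut-3-en-1-yl 2-(bromomethyl)prop-2-enoate
Product: 16 (3E)-3-chloro-4-iodobut-3-en-1-yl 2-{[(1R,5S,7R)-1-[(2R)-but-3-yn-2-yl]-7-(prop-2-en-1-yl)-6-azaspiro[4.5]decan-6-yl]methyl}prop-2-enoate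
Conditions: K2CO3, MeCN, rt → 40 °C
Reagents that add atoms: none
Why: N-alkylation (SN2/SN2′) of the hindered secondary amine by the highly reactive 2-(bromomethyl)acrylate; both pathways give the same N–CH2–C(=CH2) product.

Step 11
Reactants: 16 (3E)-3-chloro-4-iodobut-3-en-1-yl 2-{[(1R,5S,7R)-1-[(2R)-but-3-yn-2-yl]-7-(prop-2-en-1-yl)-6-azaspiro[4.5]decan-6-yl]methyl}prop-2-enoate
Product: 17 (5R,9S,13R,14R,18E)-macrocyclic ynone (15-membered lactone with C15≡C16–C17(=O), exo-methylene on C2 and allyl on C5)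
Conditions: PdCl2(PPh3)2 (10 mol%), CuI (10 mol%), Et3N (3 equiv), CO (1 atm), THF, 40 °C, slow addition (final 2 mM)
Reagents that add atoms: carbon monoxide [C-]#[O+]
Why: Proposed new method: macrocyclising carbonylative Sonogashira coupling, in which Pd(0) inserts into the vinyl C–I bond (the vinyl chloride is inert), CO insertion gives the acyl-palladium, and the tethered copper acetylide transmetalates and reductively eliminates to close the ring with retention of the 18E geometry; the closest known reactions are the intermolecular carbonylative Sonogashira coupling of vinyl iodides and carbonylative Stille macrocyclisations.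

Step 12
Reactants: 17 (5R,9S,13R,14R,18E)-macrocyclic ynone
Product: 18 (5R,9S,13R,14R,18E)-17-oxo-15,16-didehydro analogue of the target (tricyclic macrolactone ynone)
Conditions: TsOH·H2O (1.05 equiv), Hoveyda–Grubbs II (10 mol%), toluene, 60 °C; aq. NaHCO3 work-up
Reagents that add atoms: none
Why: Ring-closing metathesis between the C5 allyl group and the acrylate methylene forms the six-membered C2=C3 enoate ring; the amine is masked as its tosylate salt and the electron-poor internal ynone does not compete.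

Step 13
Reactants: 18 (5R,9S,13R,14R,18E)-17-oxo-15,16-didehydro analogue of the target
Product: 19 (5R,9S,13R,14R,17S,18E)-15,16-didehydro analogue of the target (macrocyclic propargylic alcohol)
Conditions: Ru[(S,S)-TsDPEN](p-cymene) (5 mol%), iPrOH, rt
Reagents that add atoms: none
Why: Noyori asymmetric transfer hydrogenation of an ynone reduces only the C=O; with the alkynyl group taking the role of the aryl group in the CH/π model, the (S,S)-catalyst gives the (S)-propargylic alcohol, which is the target's C17 arrangement.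

Step 14
Reactants: 19 (5R,9S,13R,14R,17S,18E)-15,16-didehydro analogue of the target
Product: 20 target CNP0129639.4 (5R,9S,13R,14S,15Z,17R,18E)
Conditions: H2 (1 atm), Lindlar catalyst, quinoline, EtOAc, rt
Reagents that add atoms: none
Why: Lindlar semi-hydrogenation adds H2 syn to the ring alkyne and gives the 15Z alkene without touching the vinyl chloride or the enoate; the labels at C14 and C17 change (R→S, S→R) only because C15/C16 drop in CIP rank.

**Compound list**
1 | propanal | CCC=O | starting material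
2 | 1-nitrocyclopent-1-ene | O=[N+]([O-])C1=CCCC1 | starting material
3 | (2R)-2-[(1R)-2-nitrocyclopentyl]propanal (epimer mixture at C–NO2) | O=C[C@H](C)[C@H]1CCCC1[N+](=O)[O-] | intermediate
4 | (1R)-1-[(2R)-but-3-yn-2-yl]-2-nitrocyclopentane (epimer mixture at C–NO2) | C#C[C@H](C)[C@H]1CCCC1[N+](=O)[O-] | intermediate
5 | tetrahydrofuran-2-ol | OC1CCCO1 | starting material
6 | (4S)-hept-6-ene-1,4-diol | C=CC[C@H](CCCO)O | intermediate
7 | (4S)-hept-6-ene-1,4-diyl dimethanesulfonate | C=CC[C@H](CCCOS(C)(=O)=O)OS(C)(=O)=O | intermediate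
8 | (4S)-7-iodohept-1-en-4-yl methanesulfonate | C=CC[C@H](CCCI)OS(C)(=O)=O | intermediate
9 | (4S)-7-{(1S,2R)-2-[(2R)-but-3-yn-2-yl]-1-nitrocyclopentyl}hept-1-en-4-yl methanesulfonate | C#C[C@H](C)[C@H]1CCC[C@@]1(CCC[C@@H](CC=C)OS(C)(=O)=O)[N+](=O)[O-] | intermediate
10 | (4S)-7-{(1S,2R)-1-amino-2-[(2R)-but-3-yn-2-yl]cyclopentyl}hept-1-en-4-yl methanesulfonate (amino mesylate) | C#C[C@H](C)[C@H]1CCC[C@@]1(CCC[C@@H](CC=C)OS(C)(=O)=O)N | intermediate
11 | (1R,5S,7R)-1-[(2R)-but-3-yn-2-yl]-7-(prop-2-en-1-yl)-6-azaspiro[4.5]decane | C#C[C@H](C)[C@H]1CCC[C@]12CCC[C@H](CC=C)N2 | intermediate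
12 | but-3-yn-1-ol | C#CCCO | starting material
13 | (3E)-3-chloro-4-iodobut-3-en-1-ol | OCC/C(Cl)=C\I | intermediate
14 | 2-(bromomethyl)prop-2-enoic acid | C=C(CBr)C(=O)O | starting material
15 | (3E)-3-chloro-4-iodobut-3-en-1-yl 2-(bromomethyl)prop-2-enoate | C=C(CBr)C(=O)OCC/C(Cl)=C\I | intermediate
16 | (3E)-3-chloro-4-iodobut-3-en-1-yl 2-{[(1R,5S,7R)-1-[(2R)-but-3-yn-2-yl]-7-(prop-2-en-1-yl)-6-azaspiro[4.5]decan-6-yl]methyl}prop-2-enoate | C#C[C@H](C)[C@H]1CCC[C@]12CCC[C@H](CC=C)N2CC(=C)C(=O)OCC/C(Cl)=C\I | intermediate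
17 | (5R,9S,13R,14R,18E)-macrocyclic ynone: 15-membered lactone C14–C15≡C16–C17(=O)–C18=C19(Cl)–C20–C21–O–C1(=O)–C2(=CH2)–C22–N–C9–C13, allyl on C5 | C[C@H]1C#CC(=O)/C=C(/Cl)CCOC(=O)C(=C)CN2[C@@H](CC=C)CCC[C@]23CCC[C@H]13 | intermediate
18 | (5R,9S,13R,14R,18E)-17-oxo-15,16-didehydro analogue of the target (C2=C3 ring closed) | C[C@H]1C#CC(=O)/C=C(/Cl)CCOC(=O)C2=CC[C@H]3CCC[C@]4(CCC[C@H]14)N3C2 | intermediate
19 | (5R,9S,13R,14R,17S,18E)-15,16-didehydro analogue of the target (17-hydroxy) | C[C@H]1C#C[C@@H](O)/C=C(/Cl)CCOC(=O)C2=CC[C@H]3CCC[C@]4(CCC[C@H]14)N3C2 | intermediate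
20 | CNP0129639.4 (5R,9S,13R,14S,15Z,17R,18E) | C[C@H]1/C=C\[C@@H](O)/C=C(/Cl)CCOC(=O)C2=CC[C@H]3CCC[C@]4(CCC[C@H]14)N3C2 | target

**Step count**
Total: 14 steps. Longest linear sequence: 10 steps (5 → 6 → 7 → 8 → 9 → 11 → 16 → 17 → 18 → 19 → 20; steps 3, 4, 5, 6, 7, 10, 11, 12, 13, 14).

**Three steps most likely to fail**

Step 6 (radical nitronate alkylation). The nitronate is hindered by the neighbouring branched side chain, and O-alkylation, 6-exo cyclisation of the radical onto the allyl group, or a low anti selectivity could erode yield. The fallback replaces the radical coupling by polar chemistry; it sets out from 4 and comes back at 9. The DBU nitronate of 4 adds to acrolein (Michael addition, again anti to the side chain) to give 3-{(1S,2R)-2-[(2R)-but-3-yn-2-yl]-1-nitrocyclopentyl}propanal F1. Wittig reaction with methoxymethylenetriphenylphosphorane gives the enol ether (1S,2R)-2-[(2R)-but-3-yn-2-yl]-1-(4-methoxybut-3-en-1-yl)-1-nitrocyclopentane F2. Aqueous HCl in THF hydrolyses it to 4-{(1S,2R)-2-[(2R)-but-3-yn-2-yl]-1-nitrocyclopentyl}butanal F3. Brown allylation with (+)-Ipc2B(allyl) gives (4S)-7-{(1S,2R)-2-[(2R)-but-3-yn-2-yl]-1-nitrocyclopentyl}hept-1-en-4-ol F4, and mesylation (MsCl, Et3N) gives 9.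

Step 11 (carbonylative macrocyclisation). Direct non-carbonylative coupling, oligomerisation or alkyne homocoupling may dominate at the dilution needed. The fallback closes the ring at the ester instead; it sets out from 11 and comes back at 17. Amine 11 is N-alkylated with acid 14 (K2CO3, MeCN/H2O) to give 2-{[(1R,5S,7R)-1-[(2R)-but-3-yn-2-yl]-7-(prop-2-en-1-yl)-6-azaspiro[4.5]decan-6-yl]methyl}prop-2-enoic acid F5. Intermolecular carbonylative Sonogashira coupling of F5 with 13 (same Pd/Cu/CO system at normal concentration) gives the seco acid 2-{[(1R,5S,7R)-1-[(2R,6E)-7-chloro-9-hydroxy-5-oxonon-6-en-3-yn-2-yl]-7-(prop-2-en-1-yl)-6-azaspiro[4.5]decan-6-yl]methyl}prop-2-enoic acid F6. Yamaguchi macrolactonisation (2,4,6-trichlorobenzoyl chloride, Et3N, then DMAP, toluene, high dilution) forms the O21–C1 bond and gives 17.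

Step 13 (transfer hydrogenation). The ketone is flanked by two π-systems (alkynyl and chloro-alkenyl), so the catalyst's facial preference could be weak or reversed inside the macrocycle. The fallback gives up catalyst control for separation and inversion; it sets out from 18 and comes back at 19. Luche reduction (NaBH4, CeCl3·7H2O, MeOH, −78 °C) gives 19 together with its epimer, the (5R,9S,13R,14R,17R,18E)-15,16-didehydro analogue of the target F7, which is separated by chromatography. Mitsunobu reaction of F7 with 4-nitrobenzoic acid (PPh3, DIAD) inverts C17 to give the (17S)-4-nitrobenzoate of 19 F8, and brief methanolysis (K2CO3, MeOH, 0 °C) gives 19.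

**Further compounds**
F1 | step 6 | 3-{(1S,2R)-2-[(2R)-but-3-yn-2-yl]-1-nitrocyclopentyl}propanal | C#C[C@H](C)[C@H]1CCC[C@@]1(CCC=O)[N+](=O)[O-]
F2 | step 6 | (1S,2R)-2-[(2R)-but-3-yn-2-yl]-1-(4-methoxybut-3-en-1-yl)-1-nitrocyclopentane (E/Z mixture) | C#C[C@H](C)[C@H]1CCC[C@@]1(CCC=COC)[N+](=O)[O-]
F3 | step 6 | 4-{(1S,2R)-2-[(2R)-but-3-yn-2-yl]-1-nitrocyclopentyl}butanal | C#C[C@H](C)[C@H]1CCC[C@@]1(CCCC=O)[N+](=O)[O-]
F4 | step 6 | (4S)-7-{(1S,2R)-2-[(2R)-but-3-yn-2-yl]-1-nitrocyclopentyl}hept-1-en-4-ol | C#C[C@H](C)[C@H]1CCC[C@@]1(CCC[C@@H](CC=C)O)[N+](=O)[O-]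
F5 | step 11 | 2-{[(1R,5S,7R)-1-[(2R)-but-3-yn-2-yl]-7-(prop-2-en-1-yl)-6-azaspiro[4.5]decan-6-yl]methyl}prop-2-enoic acid | C#C[C@H](C)[C@H]1CCC[C@]12CCC[C@H](CC=C)N2CC(=C)C(=O)O
F6 | step 11 | 2-{[(1R,5S,7R)-1-[(2R,6E)-7-chloro-9-hydroxy-5-oxonon-6-en-3-yn-2-yl]-7-(prop-2-en-1-yl)-6-azaspiro[4.5]decan-6-yl]methyl}prop-2-enoic acid | OCC/C(Cl)=C\C(=O)C#C[C@H](C)[C@H]1CCC[C@]12CCC[C@H](CC=C)N2CC(=C)C(=O)O
F7 | step 13 | (5R,9S,13R,14R,17R,18E)-15,16-didehydro analogue of the target (C17 epimer of 19) | C[C@H]1C#C[C@H](O)/C=C(/Cl)CCOC(=O)C2=CC[C@H]3CCC[C@]4(CCC[C@H]14)N3C2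
F8 | step 13 | (17S)-4-nitrobenzoate of 19 | C[C@H]1C#C[C@@H](OC(=O)c5ccc(cc5)[N+](=O)[O-])/C=C(/Cl)CCOC(=O)C2=CC[C@H]3CCC[C@]4(CCC[C@H]14)N3C2
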